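**Strategy.** The cyclohexane ring (C-5 to C-10, elemane numbering) with its vicinal vinyl (on C-10) and 3-acetoxyprop-1-en-2-yl (on C-5) groups is the retron of a Cope rearrangement of a cyclodeca-1(10),4-diene. The C-7/C-8 carbinol next to the α-methylene lactone is the retron of an allylchromium addition. Both are merged: an acyclic aldehyde carrying a 3-(bromomethyl)butenolide is cyclised by CrCl2 at C-7–C-8 to a germacranolide, which on heating in the same flask contracts by [3,3] shift, forming C-5–C-10 and four stereocentres from the single centre C-6. The precursor is built linearly by two copper-catalysed anti-carbomagnesiations of propargyl alcohol, which fix both alkene geometries.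

Key step: step 13

Remarks: Elemane numbering is used throughout: C-10 quaternary ring carbon (vinyl C-1/C-2, CH2O C-14), C-9 ring CH2, C-8 ring CH–O, C-7 and C-6 lactone ring-fusion carbons (C-6 bears the lactone oxygen), C-5 ring CH bearing C-4(=C-3H2)–C-15H2OAc, lactone C-11(=C-13H2)–C-12(=O). PMB = 4-methoxybenzyl. The target is taken with all five stereocentres exactly as in its SMILES (H-5 α, H-6 β, H-7 α, 8α-OAc, C-14 β). Which enantiomer of the chiral ligand in step 9 gives Re-face addition is an assumption to be settled on first use.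

**Step 1**
Reactants: 1 prop-2-yn-1-ol; 2 allylmagnesium bromide
Product: 5 (2Z)-2-(iodomethylidene)pent-4-en-1-ol, via bromomagnesium prop-2-yn-1-olate 3 (not isolated), via 4-allyl-2,5-dihydro-1,2-oxamagnesole 4 (not isolated)
Conditions: 2 (2.5 equiv), CuI (5 mol %), Et2O/THF, 0 → 35 °C; then I2, −20 → 0 °C
Reagents that add atoms: iodine, II
Why: Copper-catalysed anti-carbomagnesiation of the propargylic magnesium alkoxide should place the allyl group (C-9, C-8) on the internal alkyne carbon and magnesium on the terminal carbon inside a five-membered chelate, so that iodinolysis with retention gives the Z-alkene with iodine cis to CH2OH (C-14).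

**Step 2**
Reactants: 5 (2Z)-2-(iodomethylidene)pent-4-en-1-ol
Product: 6 PMB ether of 5
Conditions: NaH, PMBCl, Bu4NI (cat.), THF/DMF, 0 → 23 °C
Reagents that add atoms: 4-methoxybenzyl chloride, COc1ccc(CCl)cc1
Why: Williamson ether synthesis on the primary alkoxide should be clean, and a benzyl-type ether is chosen because a silyl ether cis to the alkenyllithium of step 5 could migrate from oxygen to carbon.

**Step 3**
Reactants: 6 PMB ether
Product: 7 (3Z)-4-iodo-3-[(4-methoxybenzyloxy)methyl]but-3-enal
Conditions: OsO4 (2 mol %), NaIO4, 2,6-lutidine, dioxane/H2O, 23 °C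
Reagents that add atoms: osmium tetroxide (catalytic oxygen carrier), O=[Os](=O)(=O)=O; sodium periodate (terminal oxidant), [Na+].[O-]I(=O)(=O)=O
Why: Lemieux–Johnson oxidation should cleave only the monosubstituted terminal alkene, because the iodine-bearing trisubstituted alkene is electron-poor and hindered toward OsO4, giving the C-8 aldehyde.

**Step 4**
Reactants: 7 β,γ-unsaturated aldehyde
Product: 8 dimethyl acetal of 7
Conditions: HC(OMe)3, MeOH, pyridinium p-toluenesulfonate (cat.), 23 °C
Reagents that add atoms: trimethyl orthoformate, COC(OC)OC; methanol, CO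
Why: Acid-catalysed acetalisation with orthoformate as dehydrating agent should mask the isomerisation-prone aldehyde without touching the PMB ether or the alkenyl iodide.

**Step 5**
Reactants: 8 alkenyl iodide acetal; 9 oxirane
Product: 11 (3Z)-6,6-dimethoxy-4-[(4-methoxybenzyloxy)methyl]hex-3-en-1-ol, via alkenyllithium 10 (not isolated)
Conditions: t-BuLi (2.1 equiv), Et2O, −78 °C; then 9, −78 → 0 °C; H2O
Reagents that add atoms: none
Why: Iodine–lithium exchange proceeds with retention of alkene geometry, and the alkenyllithium should open oxirane by SN2 attack to give the homoallylic alcohol that supplies C-2 and C-3.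

**Step 6**
Reactants: 11 homoallylic alcohol
Product: 12 homoallylic bromide
Conditions: CBr4, PPh3, 2,6-lutidine, CH2Cl2, 0 °C
Reagents that add atoms: tetrabromomethane, BrC(Br)(Br)Br
Why: The Appel reaction converts the primary alcohol into the bromide under near-neutral conditions that the acetal tolerates.

**Step 7**
Reactants: 12 homoallylic bromide; 1 prop-2-yn-1-ol
Product: 16 (2Z,5Z)-2-(iodomethylidene)-8,8-dimethoxy-6-[(4-methoxybenzyloxy)methyl]oct-5-en-1-ol, via Grignard reagent 13 (not isolated), via chloromagnesium prop-2-yn-1-olate 14 (not isolated), via oxamagnesole chelate 15 (not isolated)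
Conditions: Mg, Et2O, 35 °C (12 → 13); 1 pre-treated with i-PrMgCl (1.0 equiv), THF, 0 °C (→ 14); combined, CuI (15 mol %), 23 → 40 °C; then I2, −20 → 0 °C
Reagents that add atoms: iodine, II
Why: The primary alkyl Grignard reagent should add under CuI catalysis in the anti sense to the pre-formed magnesium alkoxide of propargyl alcohol, and iodinolysis of the chelated alkenylmagnesium with retention should give the second Z-alkene with iodine (the future C-5 terminus) cis to CH2OH (C-15).

**Step 8**
Reactants: 16 iodo alcohol
Product: 17 acetate of 16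
Conditions: Ac2O, pyridine, DMAP (cat.), CH2Cl2, 0 °C
Reagents that add atoms: acetic anhydride, CC(=O)OC(C)=O
Why: Nucleophile-catalysed acetylation of the primary allylic alcohol installs the C-15 acetate of the target.

**Step 9**
Reactants: 17 alkenyl iodide acetate; 18 acrolein
Product: 20 (S)-configured bis-allylic alcohol, via alkenylchromium dichloride 19 (not isolated)
Conditions: CrCl2 (4 equiv), NiCl2 (2 mol %), chiral ligand N-[2-(4-isopropyl-4,5-dihydro-1,3-oxazol-2-yl)-6-methylphenyl]methanesulfonamide (4.4 equiv, the enantiomer that directs Re-face attack), Et3N, THF, 23 °C; 18 (3 equiv)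
Reagents that add atoms: none
Why: Asymmetric Nozaki–Hiyama–Kishi alkenylation (nickel-catalysed activation of the C–I bond, transmetalation to trivalent chromium, 1,2-addition with retention of alkene geometry) under control of the chromium-bound oxazoline–sulfonamide ligand should deliver the alkenyl group to the Re face of acrolein and so set C-6 as S.

**Step 10**
Reactants: 20 (S)-alcohol; 21 2-(bromomethyl)prop-2-enoic acid
Product: 22 2-(bromomethyl)acrylate ester of 20
Conditions: N,N'-diisopropylcarbodiimide, DMAP (5 mol %), CH2Cl2, −20 → 0 °C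
Reagents that add atoms: none
Why: Steglich esterification acylates the secondary alcohol at oxygen, so the C-6 configuration is retained, and low DMAP loading and temperature should spare the allylic bromide.

**Step 11**
Reactants: 22 acrylate ester
Product: 23 (R)-5-alkenyl-3-(bromomethyl)furan-2(5H)-one
Conditions: second-generation Hoveyda–Grubbs catalyst RuCl2(H2IMes)(=CH–C6H4-2-O-iPr) (10 mol %), toluene (5 mM), 80 °C
Reagents that add atoms: none
Why: Ring-closing metathesis between the monosubstituted vinyl group and the 1,1-disubstituted acrylate alkene should close the butenolide with loss of ethylene, the two trisubstituted alkenes being too hindered to compete.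

**Step 12**
Reactants: 23 butenolide acetal
Product: 24 butenolide aldehyde
Conditions: p-TsOH·H2O (10 mol %), acetone/H2O (10:1), 0 → 23 °C; used at once
Reagents that add atoms: water, O
Why: Mild acid-catalysed acetal hydrolysis should release the β,γ-unsaturated C-8 aldehyde while the acetate, PMB ether, lactone and allylic bromide survive.

**Step 13**
Reactants: 24 butenolide aldehyde
Product: 27 15-acetoxy-8α-hydroxy-14-(4-methoxybenzyloxy)elema-1,3,11(13)-trien-12,6α-olide, via allylchromium dichloride 25 (not isolated), via germacranolide chromium alkoxide 26 (not isolated)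
Conditions: CrCl2 (10 equiv), degassed THF, 25 °C, slow addition of 24 (final 2 mM); then the same flask sealed, 150 °C; H2O
Reagents that add atoms: none
Why: Divalent chromium reduces the allylic bromide to allylchromium 25, which adds through its γ-carbon C-7 to the C-8 aldehyde in a chair-like six-centre transition state (Nozaki–Hiyama–Kishi allylation; closest precedent: chromium-mediated allylative macrocyclisations to germacranolides), closing the ten-membered carbocycle and unveiling the α-methylene lactone; on heating, the 1(10),4-diene of 26 undergoes the Cope rearrangement known for germacranolides, forming C-5–C-10, breaking C-2–C-3 and contracting the macrocycle to the cyclohexane. The modes of closure are therefore an intramolecular SE2′ carbonyl addition for the ten-membered ring and a transannular [3,3]-sigmatropic shift through a chair transition state for the six-membered ring. C-7 is set by bond formation on the butenolide face opposite the C-6 side chain (trans lactone), and C-8 by the anti preference of the γ-substituted allylchromium, whose C-6 substituent is held trans to CH2Cr by the lactone ring. C-5 and C-10 follow from the chair Cope transition state of the two ring-trans trisubstituted alkenes, whose crossed arrangement is fixed by the trans-fused lactone, giving H-5 α, an equatorial vinyl group and axial C-14. The step needs cyclisation over oligomerisation (high dilution, slow addition), γ- over α-attack (inherent to allylchromium) and a Cope equilibrium on the elemane side (loss of medium-ring strain, all ring substituents but C-14 equatorial); the substitution-inert trivalent chromium alkoxide should keep O-8 from attacking the lactone during heating.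

**Step 14**
Reactants: 27 elemanolide alcohol
Product: 28 8α,15-diacetoxy-14-(4-methoxybenzyloxy)elema-1,3,11(13)-trien-12,6α-olide
Conditions: Ac2O, DMAP, pyridine, CH2Cl2, 23 °C
Reagents that add atoms: acetic anhydride, CC(=O)OC(C)=O
Why: DMAP-catalysed acetylation of the equatorial secondary C-8 alcohol gives the second acetate with retention of configuration.

**Step 15**
Reactants: 28 PMB-protected diacetate
Product: 29 target, 8α,15-diacetoxy-14-hydroxyelema-1,3,11(13)-trien-12,6α-olide
Conditions: DDQ, CH2Cl2/pH 7 phosphate buffer (10:1), 0 → 23 °C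
Reagents that add atoms: none
Why: Oxidative PMB cleavage by DDQ (hydride abstraction, then hydrolysis of the oxocarbenium ion) should free the C-14 alcohol without touching the acetates, the α-methylene lactone or the alkenes.

**Compound list**

1 | prop-2-yn-1-ol (propargyl alcohol) | C#CCO | starting material
2 | allylmagnesium bromide | C=CC[Mg]Br | starting material
3 | bromomagnesium prop-2-yn-1-olate | C#CCO[Mg]Br | intermediate (not isolated)
4 | 4-allyl-2,5-dihydro-1,2-oxamagnesole (cyclic alkenylmagnesium alkoxide, Mg on the alkene CH cis to CH2O) | C=CCC1=C[Mg]OC1 | intermediate (not isolated)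
5 | (2Z)-2-(iodomethylidene)pent-4-en-1-ol (iodine cis to CH2OH) | OC/C(CC=C)=C\I | intermediate
6 | 1-({[(2Z)-2-(iodomethylidene)pent-4-en-1-yl]oxy}methyl)-4-methoxybenzene | COc1ccc(COC/C(CC=C)=C\I)cc1 | intermediate
7 | (3Z)-4-iodo-3-[(4-methoxybenzyloxy)methyl]but-3-enal | COc1ccc(COC/C(CC=O)=C\I)cc1 | intermediate
8 | 1-({[(2Z)-3-iodo-2-(2,2-dimethoxyethyl)prop-2-en-1-yl]oxy}methyl)-4-methoxybenzene | COc1ccc(COC/C(CC(OC)OC)=C\I)cc1 | intermediate
9 | oxirane | C1CO1 | starting material
10 | [(1Z)-4,4-dimethoxy-2-[(4-methoxybenzyloxy)methyl]but-1-en-1-yl]lithium | COc1ccc(COC/C(CC(OC)OC)=C\[Li])cc1 | intermediate (not isolated)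
11 | (3Z)-6,6-dimethoxy-4-[(4-methoxybenzyloxy)methyl]hex-3-en-1-ol | COc1ccc(COC/C(CC(OC)OC)=C\CCO)cc1 | intermediate
12 | 1-({[(2Z)-5-bromo-2-(2,2-dimethoxyethyl)pent-2-en-1-yl]oxy}methyl)-4-methoxybenzene | COc1ccc(COC/C(CC(OC)OC)=C\CCBr)cc1 | intermediate
13 | bromo[(3Z)-6,6-dimethoxy-4-[(4-methoxybenzyloxy)methyl]hex-3-en-1-yl]magnesium | COc1ccc(COC/C(CC(OC)OC)=C\CC[Mg]Br)cc1 | intermediate (not isolated)
14 | chloromagnesium prop-2-yn-1-olate | C#CCO[Mg]Cl | intermediate (not isolated)
15 | 4-substituted 2,5-dihydro-1,2-oxamagnesole carrying the (3Z)-hexenyl chain of 13 at C-4 | COc1ccc(COC/C(CC(OC)OC)=C\CCC2=C[Mg]OC2)cc1 | intermediate (not isolated)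
16 | (2Z,5Z)-2-(iodomethylidene)-8,8-dimethoxy-6-[(4-methoxybenzyloxy)methyl]oct-5-en-1-ol | COc1ccc(COC/C(CC(OC)OC)=C\CC/C(CO)=C/I)cc1 | intermediate
17 | (2Z,5Z)-2-(iodomethylidene)-8,8-dimethoxy-6-[(4-methoxybenzyloxy)methyl]oct-5-en-1-yl acetate | COc1ccc(COC/C(CC(OC)OC)=C\CC/C(COC(C)=O)=C/I)cc1 | intermediate
18 | acrolein (prop-2-enal) | C=CC=O | starting material
19 | alkenylchromium dichloride derived from 17 (Cr in place of I, geometry retained) | COc1ccc(COC/C(CC(OC)OC)=C\CC/C(COC(C)=O)=C/[Cr](Cl)Cl)cc1 | intermediate (not isolated)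
20 | (2Z,5Z)-2-[(2S)-2-hydroxybut-3-en-1-ylidene]-8,8-dimethoxy-6-[(4-methoxybenzyloxy)methyl]oct-5-en-1-yl acetate | COc1ccc(COC/C(CC(OC)OC)=C\CC/C(COC(C)=O)=C/[C@@H](O)C=C)cc1 | intermediate
21 | 2-(bromomethyl)prop-2-enoic acid | C=C(CBr)C(=O)O | starting material
22 | 2-(bromomethyl)prop-2-enoate ester of 20 at the (S)-carbinol oxygen | COc1ccc(COC/C(CC(OC)OC)=C\CC/C(COC(C)=O)=C/[C@@H](OC(=O)C(=C)CBr)C=C)cc1 | intermediate
23 | (2Z,5Z)-2-{[(2R)-4-(bromomethyl)-5-oxo-2,5-dihydrofuran-2-yl]methylidene}-8,8-dimethoxy-6-[(4-methoxybenzyloxy)methyl]oct-5-en-1-yl acetate | COc1ccc(COC/C(CC(OC)OC)=C\CC/C(COC(C)=O)=C/[C@H]2OC(=O)C(CBr)=C2)cc1 | intermediate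
24 | (2Z,5Z)-2-{[(2R)-4-(bromomethyl)-5-oxo-2,5-dihydrofuran-2-yl]methylidene}-6-[(4-methoxybenzyloxy)methyl]-8-oxooct-5-en-1-yl acetate | COc1ccc(COC/C(CC=O)=C\CC/C(COC(C)=O)=C/[C@H]2OC(=O)C(CBr)=C2)cc1 | intermediate
25 | allylchromium dichloride derived from 24 (CH2CrCl2 in place of CH2Br) | COc1ccc(COC/C(CC=O)=C\CC/C(COC(C)=O)=C/[C@H]2OC(=O)C(C[Cr](Cl)Cl)=C2)cc1 | intermediate (not isolated)
26 | chromium dichloride 8α-alkoxide of 15-acetoxy-14-(4-methoxybenzyloxy)-6βH,7αH-germacra-1(10),4,11(13)-trien-12,6-olide (both ring alkenes ring-trans: C-2 anti to C-9, C-3 anti to C-6) | Cl[Cr](Cl)O[C@H]1C/C(COCc3ccc(OC)cc3)=C/CC/C(COC(C)=O)=C/[C@H]2OC(=O)C(=C)[C@H]12 | intermediate (not isolated)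
27 | 15-acetoxy-8α-hydroxy-14-(4-methoxybenzyloxy)-5αH,6βH,7αH-elema-1,3,11(13)-trien-12,6-olide (C-14 β) | C=C[C@]1(COCc3ccc(OC)cc3)C[C@H](O)[C@H]2C(=C)C(=O)O[C@@H]2[C@H]1C(=C)COC(C)=O | intermediate
28 | 8α,15-diacetoxy-14-(4-methoxybenzyloxy)-5αH,6βH,7αH-elema-1,3,11(13)-trien-12,6-olide | C=C[C@]1(COCc3ccc(OC)cc3)C[C@H](OC(C)=O)[C@H]2C(=C)C(=O)O[C@@H]2[C@H]1C(=C)COC(C)=O | intermediate
29 | 8α,15-diacetoxy-14-hydroxy-5αH,6βH,7αH-elema-1,3,11(13)-trien-12,6-olide (CNP0240658.1) | C=C[C@]1(CO)C[C@H](OC(C)=O)[C@H]2C(=C)C(=O)O[C@@H]2[C@H]1C(=C)COC(C)=O | target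

**Step count.** Total: 15 steps. Longest linear sequence: 15 steps (from 1 and 2).

**Steps most likely to fail**

Step 13. The Cope equilibrium may not be reached, or the material may be eroded by oligomerisation, lactone migration to O-8 or reduction in the hot chromium medium; the ring closure could also give the C-7 or C-8 epimer. Fallback: setting out from 24, the chromium-mediated ring closure alone is run at 25 °C and worked up to give the germacranolide alcohol F1. Acetylation (Ac2O, DMAP, pyridine) gives the germacranolide acetate F2, and the Cope rearrangement is then run on this neutral, metal-free compound in o-xylene at 140–180 °C, which rejoins the route at 28. This uncouples the two bond formations but keeps both disconnections.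

Step 9. Facial selectivity in the ligand-controlled addition to acrolein may be poor, giving material of low enantiomeric purity at C-6. Fallback: setting out from 17, the same NiCl2/CrCl2 coupling with 18 is run without chiral ligand to give the racemic allylic alcohol F3. Oxidation with Dess–Martin periodinane gives the cross-conjugated dienone F4, and Corey–Bakshi–Shibata reduction (BH3·SMe2, (R)-2-methyl-CBS-oxazaborolidine, the trisubstituted alkenyl group acting as the large substituent) rejoins the route at 20.

Step 11. The ruthenium carbene may be deactivated by the allylic bromide, or the bromide may be lost by SN2′ substitution during esterification and metathesis. Fallback: setting out from 20, Steglich esterification with 2-{[(tert-butyldimethylsilyl)oxy]methyl}prop-2-enoic acid (C=C(CO[Si](C)(C)C(C)(C)C)C(=O)O) gives the silyloxymethyl acrylate F5. Ring-closing metathesis gives the silyloxymethyl butenolide F6, HF·pyridine gives the hydroxymethyl butenolide F7, and Appel bromination (CBr4, PPh3) rejoins the route at 23.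

**Further compounds**

F1 | step 13 | 15-acetoxy-8α-hydroxy-14-(4-methoxybenzyloxy)-6βH,7αH-germacra-1(10),4,11(13)-trien-12,6-olide | O[C@H]1C/C(COCc3ccc(OC)cc3)=C/CC/C(COC(C)=O)=C/[C@H]2OC(=O)C(=C)[C@H]12
F2 | step 13 | 8α,15-diacetoxy-14-(4-methoxybenzyloxy)-6βH,7αH-germacra-1(10),4,11(13)-trien-12,6-olide | CC(=O)O[C@H]1C/C(COCc3ccc(OC)cc3)=C/CC/C(COC(C)=O)=C/[C@H]2OC(=O)C(=C)[C@H]12
F3 | step 9 | racemic (2Z,5Z)-2-(2-hydroxybut-3-en-1-ylidene)-8,8-dimethoxy-6-[(4-methoxybenzyloxy)methyl]oct-5-en-1-yl acetate | COc1ccc(COC/C(CC(OC)OC)=C\CC/C(COC(C)=O)=C/C(O)C=C)cc1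
F4 | step 9 | (2Z,5Z)-8,8-dimethoxy-6-[(4-methoxybenzyloxy)methyl]-2-(2-oxobut-3-en-1-ylidene)oct-5-en-1-yl acetate | COc1ccc(COC/C(CC(OC)OC)=C\CC/C(COC(C)=O)=C/C(=O)C=C)cc1
F5 | step 11 | 2-{[(tert-butyldimethylsilyl)oxy]methyl}prop-2-enoate ester of 20 | COc1ccc(COC/C(CC(OC)OC)=C\CC/C(COC(C)=O)=C/[C@@H](OC(=O)C(=C)CO[Si](C)(C)C(C)(C)C)C=C)cc1
F6 | step 11 | analogue of 23 with CH2OSi(t-Bu)Me2 in place of CH2Br | COc1ccc(COC/C(CC(OC)OC)=C\CC/C(COC(C)=O)=C/[C@H]2OC(=O)C(CO[Si](C)(C)C(C)(C)C)=C2)cc1
F7 | step 11 | analogue of 23 with CH2OH in place of CH2Br | COc1ccc(COC/C(CC(OC)OC)=C\CC/C(COC(C)=O)=C/[C@H]2OC(=O)C(CO)=C2)cc1
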